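**Plan**
- Retrosynthesis: the C4 ketone is taken back to a C4–OMe ether (an oxidation-level helper). Ring C is then cut at C3–C4 and O1–C2 in one retro-[4+2] step.
- Enabling feature: O1–C8a=C4a–C4 of rings A and C, with C4 at the aldehyde level, is an ortho-quinone methide (a 1-oxadiene). C2=C3 with the 4-methoxyphenyl group on C2 is an electron-rich styrene.
- Forward: ring A is completed first (formylation, bromination and methoxylation of 3,4,5-trimethoxyphenol). Ring B arrives intact in 4-methoxystyrene. Ring C forms last, in one operation, from the salicylaldehyde and the styrene.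
- Stereochemistry: C2 (S) is set in the cycloaddition by a chiral Brønsted acid through its counter-anion. The temporary C4 centre disappears when DDQ converts C4–OMe into C4=O.

Key step: step 4

Remark: the sense of induction of the chiral acid in step 4 cannot be predicted with certainty. Whichever enantiomer of the acid delivers the 2S product in a pilot run is to be used. Flavanone numbering (O1, C2, C3, C4, C4a, C5–C8, C8a) is used throughout.

**Step 1**
Reactants: 1 3,4,5-trimethoxyphenol
Product: 3 2-hydroxy-4,5,6-trimethoxybenzaldehyde, via 2-(hydroxymethyl)-3,4,5-trimethoxyphenol 2 (not isolated)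
Conditions: MgCl2, Et3N, (CH2O)n, MeCN, reflux; then 1 M HCl
Reagents that add atoms: formaldehyde (as paraformaldehyde), C=O
Why: Magnesium-phenoxide-directed ortho-formylation (Casnati–Skattebøl reaction): the chelated phenoxide adds formaldehyde at one of its two equivalent ortho carbons, a second formaldehyde oxidises the benzylic alkoxide of 2 by Oppenauer-type hydride transfer, and the chelated product should resist a second formylation.

**Step 2**
Reactants: 3 2-hydroxy-4,5,6-trimethoxybenzaldehyde
Product: 4 3-bromo-2-hydroxy-4,5,6-trimethoxybenzaldehyde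
Conditions: NBS, MeCN, 0 °C to rt
Reagents that add atoms: N-bromosuccinimide, O=C1CCC(=O)N1Br
Why: Electrophilic aromatic bromination should occur at the only free ring position, which is ortho to the hydroxyl group and ortho/para to methoxy groups.

**Step 3**
Reactants: 4 3-bromo-2-hydroxy-4,5,6-trimethoxybenzaldehyde
Product: 5 2-hydroxy-3,4,5,6-tetramethoxybenzaldehyde
Conditions: NaOMe (excess), CuBr (10 mol%), DMF/MeOH, 110 °C; then 1 M HCl
Reagents that add atoms: sodium methoxide, [Na+].[O-]C
Why: Copper-catalysed Ullmann-type methoxylation of an aryl bromide ortho to a phenoxide, the reaction type that converts 5-bromovanillin into syringaldehyde with a free aldehyde present.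

**Step 4**
Reactants: 5 2-hydroxy-3,4,5,6-tetramethoxybenzaldehyde; 6 4-methoxystyrene (1-ethenyl-4-methoxybenzene)
Product: 9 (2S,4S)-4,5,6,7,8-pentamethoxy-2-(4-methoxyphenyl)chromane, via 2-(dimethoxymethyl)-3,4,5,6-tetramethoxyphenol 7 (not isolated), via (6E)-2,3,4,5-tetramethoxy-6-(methoxymethylidene)cyclohexa-2,4-dien-1-one 8 (not isolated)
Conditions: HC(OMe)3, Amberlyst-15, CH2Cl2, rt, filter, evaporate; then 6 (2 equiv), 3,3'-bis(2,4,6-triisopropylphenyl)-1,1'-binaphthyl-2,2'-diyl N-triflylphosphoramide (5 mol%) of the required handedness, 5 Å MS, toluene, −30 °C; Et3N quench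
Reagents that add atoms: trimethyl orthoformate, COC(OC)OC
Why: Proposed new method: the chiral acid ionises acetal 7 to the oxocarbenium ion/ortho-quinone methide 8 (geometry written as E for definiteness), held as a hydrogen-bonded ion pair, and alkene 6 adds through C3 to the methide carbon C4 while the carbonyl oxygen O1 closes on the benzylic carbon C2, an inverse-electron-demand oxa-[4+2] cycloaddition that restores the aromaticity of ring A. The closest known reaction types are the chiral N-triflylphosphoramide-catalysed [4+2] cycloaddition of aryl-substituted ortho-quinone methides with styrenes, the confined chiral acid-catalysed intramolecular [4+2] cycloaddition of salicylaldehyde-derived alkoxy ortho-quinone methides, and the racemic Sc(OTf)3-mediated union of salicylaldehydes, orthoformate and alkenes to 4-alkoxychromanes; the intermolecular enantioselective case with an alkoxy ortho-quinone methide is the new element. Ring C closes as the six-membered adduct of a concerted but asynchronous [4+2] event (C3–C4 bonding ahead of O1–C2), or in the stepwise limit by 6-endo capture of the 4-methoxybenzyl cation by the phenolic oxygen inside the ion pair. C2 is set by the chiral counter-anion, which sits on O1–H beside the forming O1–C2 bond and leaves one face of the alkene open, while C4 follows from endo approach and is erased in step 5. The step needs regioselectivity, secured by the cation-stabilising 4-methoxyphenyl group on C2, and the same sense at C2 in whatever C4 epimers form, secured by endo selectivity within the chiral pocket. It also needs chemoselectivity over acid-induced oligomerisation of 6, secured by the much easier ionisation of 7 and by the absence of any free C–H position on ring A.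

**Step 5**
Reactants: 9 (2S,4S)-4,5,6,7,8-pentamethoxy-2-(4-methoxyphenyl)chromane
Product: 10 (2S)-5,6,7,8-tetramethoxy-2-(4-methoxyphenyl)chroman-4-one [(2S)-5,6,7,8,4'-pentamethoxyflavanone]
Conditions: DDQ (1.2 equiv), CH2Cl2/pH 7 phosphate buffer (10:1), 0 °C
Reagents that add atoms: water, O
Why: DDQ oxidation of an electron-rich benzylic methyl ether: hydride abstraction from C4 (benzylic to the pentaoxygenated ring A and alpha to OMe) gives an oxocarbenium ion that water hydrolyses to the ketone, while C2, which is not benzylic to ring A, should react more slowly and keep its configuration under buffered, base-free conditions.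

**Compound list**
1 | 3,4,5-trimethoxyphenol | COc1cc(O)cc(OC)c1OC | starting material
2 | 2-(hydroxymethyl)-3,4,5-trimethoxyphenol (as its magnesium salt, not isolated) | OCc1c(O)cc(OC)c(OC)c1OC | intermediate
3 | 2-hydroxy-4,5,6-trimethoxybenzaldehyde | O=Cc1c(O)cc(OC)c(OC)c1OC | intermediate
4 | 3-bromo-2-hydroxy-4,5,6-trimethoxybenzaldehyde | O=Cc1c(O)c(Br)c(OC)c(OC)c1OC | intermediate
5 | 2-hydroxy-3,4,5,6-tetramethoxybenzaldehyde | O=Cc1c(O)c(OC)c(OC)c(OC)c1OC | intermediate
6 | 4-methoxystyrene | C=Cc1ccc(OC)cc1 | starting material
7 | 2-(dimethoxymethyl)-3,4,5,6-tetramethoxyphenol (not isolated) | COC(OC)c1c(O)c(OC)c(OC)c(OC)c1OC | intermediate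
8 | (6E)-2,3,4,5-tetramethoxy-6-(methoxymethylidene)cyclohexa-2,4-dien-1-one (ortho-quinone methide, not isolated) | CO/C=C1/C(=O)C(OC)=C(OC)C(OC)=C1OC | intermediate
9 | (2S,4S)-4,5,6,7,8-pentamethoxy-2-(4-methoxyphenyl)chromane (2,4-cis) | COc1ccc([C@@H]2C[C@H](OC)c3c(OC)c(OC)c(OC)c(OC)c3O2)cc1 | intermediate
10 | (2S)-5,6,7,8-tetramethoxy-2-(4-methoxyphenyl)chroman-4-one | COc1ccc([C@@H]2CC(=O)c3c(OC)c(OC)c(OC)c(OC)c3O2)cc1 | target

**Totals**
Total step count: 5. Longest linear sequence: 5 steps (1 → 3 → 4 → 5 → 9 → 10).

**Steps most likely to fail**

1. Step 4 (proposed new method). The ion pair may discriminate poorly between the faces of the unfunctionalised alkene, the endo/exo preference may be low so that C2 is not uniform, or acid-induced oligomerisation of the styrene may outrun the cycloaddition. Fallback with known chemistry, setting out from 5 and returning at 10: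
   - Addition of MeMgBr (THF, 0 °C) should give 2-(1-hydroxyethyl)-3,4,5,6-tetramethoxyphenol F1.
   - MnO2 (CH2Cl2) should oxidise the benzylic alcohol to 1-(2-hydroxy-3,4,5,6-tetramethoxyphenyl)ethan-1-one F2.
   - Heating with N,N-dimethylformamide dimethyl acetal should give (2E)-3-(dimethylamino)-1-(2-hydroxy-3,4,5,6-tetramethoxyphenyl)prop-2-en-1-one F3.
   - Aqueous HCl should close F3, with loss of dimethylamine, to 5,6,7,8-tetramethoxy-4H-chromen-4-one F4.
   - Enantioselective conjugate addition of 4-methoxyphenylboronic acid to F4, with Pd(OCOCF3)2 and the tert-butyl pyridine–oxazoline ligand antipode that delivers 2S, then gives 10.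

2. Step 5. Hydride abstraction may also occur at C2, or the product may be dehydrogenated further to the flavone; either process destroys the C2 centre. Fallback, setting out from 9 and returning at 10: solvolysis with pyridinium p-toluenesulfonate in aqueous acetone should exchange the C4 methoxy group for hydroxyl through the stabilised C4 cation, with no oxidant present. This gives (2S)-5,6,7,8-tetramethoxy-2-(4-methoxyphenyl)chroman-4-ol F5 as a mixture of C4 epimers. Dess–Martin periodinane (NaHCO3, CH2Cl2) then oxidises the alcohol to 10.

3. Step 3. C–O coupling at the doubly ortho-flanked C–Br bond may be slow, leaving room for reductive loss of bromine and for base-induced degradation of the aldehyde in hot methoxide. Fallback, setting out from 1 and returning at 5, which moves the oxygenation ahead of the formylation so that no aldehyde is present during the coupling: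
   - NBS (1 equiv, CH2Cl2, −78 °C) should give 2-bromo-3,4,5-trimethoxyphenol F6.
   - NaOMe/CuBr in DMF/MeOH should give 2,3,4,5-tetramethoxyphenol F7.
   - MgCl2/Et3N/paraformaldehyde formylation at the single free ring position, through 2-(hydroxymethyl)-3,4,5,6-tetramethoxyphenol F8 (not isolated), then gives 5.

**Further compounds**
F1 | step 4 | 2-(1-hydroxyethyl)-3,4,5,6-tetramethoxyphenol (racemic) | CC(O)c1c(O)c(OC)c(OC)c(OC)c1OC
F2 | step 4 | 1-(2-hydroxy-3,4,5,6-tetramethoxyphenyl)ethan-1-one | CC(=O)c1c(O)c(OC)c(OC)c(OC)c1OC
F3 | step 4 | (2E)-3-(dimethylamino)-1-(2-hydroxy-3,4,5,6-tetramethoxyphenyl)prop-2-en-1-one | CN(C)/C=C/C(=O)c1c(O)c(OC)c(OC)c(OC)c1OC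
F4 | step 4 | 5,6,7,8-tetramethoxy-4H-chromen-4-one | O=c1ccoc2c(OC)c(OC)c(OC)c(OC)c12
F5 | step 5 | (2S)-5,6,7,8-tetramethoxy-2-(4-methoxyphenyl)chroman-4-ol (C4 epimers) | COc1ccc([C@@H]2CC(O)c3c(OC)c(OC)c(OC)c(OC)c3O2)cc1
F6 | step 3 | 2-bromo-3,4,5-trimethoxyphenol | COc1cc(O)c(Br)c(OC)c1OC
F7 | step 3 | 2,3,4,5-tetramethoxyphenol | COc1cc(O)c(OC)c(OC)c1OC
F8 | step 3 | 2-(hydroxymethyl)-3,4,5,6-tetramethoxyphenol (not isolated) | OCc1c(O)c(OC)c(OC)c(OC)c1OC
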